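## Analysis of the target

Target 30 is a cyclohex-3-ene. With the ring numbered C1 = quaternary carbinol carbon (bearing the benzoyloxymethyl carbon C7), C2 = CHCl, C3=C4, C5 = CHOH and C6 = CHOBz, it has four contiguous stereocentres C5–C6–C1–C2 of configuration (1R,2R,5S,6R). The C1 hydroxyl is cis to the C6 benzoate and trans to both the C2 chlorine and the C5 hydroxyl, so C7, the chlorine and the C5 oxygen lie on one face and the C1 and C6 oxygens on the other. The C1–OH/C2–Cl pair is a trans chlorohydrin that closes to an epoxide with base, the secondary allylic chloride beside a quaternary carbon can ionise or transpose, and the C6 benzoate sits between two free hydroxyls to which it can migrate. The difficulty is threefold: four oxygens (C1, C5, C6, C7) in two different end states must be told apart, the quaternary carbinol must be built with control, and chlorine must be placed with defined configuration on a hindered allylic carbon where substitution is unreliable. The strategy rests on the C1–C2 bond, which joins the quaternary carbinol carbon to the allylic chloride carbon next to C3=C4. With C7 at the carboxyl level, C7(=O)–C1–C2–C3=C4 is a γ,δ-unsaturated acid, the array left by a [3,3] shift of a ketene acetal O–C7=C1 onto an (E)-2-chlorovinyl group on C4. Undoing that shift leaves a δ-lactone (ring O–C7–C1–C6–C5–C4) whose oxygenated carbons C1, C6 and C5 have the configuration of D-xylose (1), so the absolute stereochemistry can be bought.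

## Retrosynthetic reasoning

Unmasking and esters (30 back to 24). The tertiary C1 hydroxyl and the allylic C5 hydroxyl of 30 are revealed last and without base, so their O–H bonds go back to two Si–O bonds in 29. The two benzoate C–O bonds are cut together, to diol 27 and two molecules of 28, because the C7 and C6 oxygens are the only ones to be acylated. The C6 oxygen of 27 goes back to a p-methoxybenzyl ether (26), and C7 is raised from alcohol to carboxyl (acid 24). This gives a γ,δ-unsaturated acid whose three ring oxygens carry two kinds of ether, the C6 one distinct. The forward steps must reduce a neopentyl-type acid and remove a benzyl-type ether without touching the allylic chloride.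

Key disconnection (24 back to 21). In 24 the C1–C2 bond is cut, the alkene moves back from C3=C4 to C2=C3, and C4 is rejoined to a carboxyl oxygen. This reverses a [3,3] shift and gives δ-lactone 21, by way of silyl ester 23 and silyl ketene acetal 22. This bond is chosen because its cleavage removes two stereocentres (C1, C2), the quaternary carbon and the carbocycle at once, and leaves a ring oxygen with three consecutive oxygenated carbons, the pattern of a pentose. The forward reaction must close the ring through a boat and hand the C4 configuration on to C1 and C2.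

Lactone (21 back to 18). The acyl C7–O bond of 21 is cut and C7 lowered to the alcohol level, giving 1,5-diol 18 by way of lactol 20 and hydroxy aldehyde 19. The oxidation comes at the end of the chain work, so no ester is present while organometallic and hydride reagents are in use.

Ether from acetal (18 back to 17). The benzylic C–H bond of the C6 ether in 18 is cut so that this carbon is shared with the C7 oxygen, giving cyclic arylidene acetal 17. One acetal protects two oxygens through the chain-building steps and later delivers an ether on the secondary C6 oxygen and a free primary C7 hydroxyl.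

Chloroalkene (17 back to 14 and 15). The C2–Cl bond is cut, giving terminal alkyne 14 and 15 as the chlorine source, by way of alkenylzirconocene 16. Hydrometalation fixes the (E) geometry that the key step turns into the C2 configuration.

Carbinol C4 (14 back to 13 and 12). The silyl cap is returned to the alkyne (13) and the C4–H bond of the carbinol is cut, giving ynone 12. A ketone is preferred to acetylide addition on an aldehyde because the reducing catalyst, not the substrate, then decides the C4 configuration.

Chain extension (12 back to 9 and 10). The C3–C4 bond is cut, giving amide 9 and alkyne 10 (used as its lithium salt 11). The amide stops cleanly at the ketone stage.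

Protected xylonic acid (9 back to 1). The two Si–O bonds go back to 7 and 8. The amide C–N bond goes back to lactone 4 and 5 (used as 6); opening 4 exposes exactly the two hydroxyls, the future C5 and C1 oxygens, that need the same silyl group. The acetal goes back to 2 and 3; only O3 and O5 of 2 are cis, so the future C6 and C7 oxygens are paired. Lactone 2 is the oxidation product of 1, whose C1–C5 become C4, C5, C6, C1 and C7 of the target.

## Alternatives that were turned down

Alternative 1: The disconnection removes the C5–O and C6–O bonds of an oxirane from an achiral cyclohexa-2,5-dienol, the arene hydrate A1, which a Birch reduction of an aromatic precursor would supply. In the forward key step a chiral bishydroxamic acid complex of Hf(OtBu)4 with an alkyl hydroperoxide epoxidises one of the two enantiotopic alkenes on the face of the C1 hydroxyl. This gives the syn epoxy alcohol A2 and fixes C1, C5 and C6 at once. In its favour, the skeleton comes from a cheap arene in very few steps, no protecting group is needed up to A2, and hydroxyl delivery gives the cis C1–O/C6–O relation directly. On step economy and on catalytic rather than chiral-pool induction it is stronger than the chosen route. Against it, A1 is a tertiary bis-allylic alcohol that rearomatises by loss of water under Lewis acids, and the whole absolute configuration depends on a desymmetrisation untested on this substrate type. A2 also still lacks C2 and has the wrong C5 configuration. Its epoxide must be opened at C5 with inversion, and the remaining C2=C3 alkene with the C4 methylene must be turned into the C2 chloride and the C3=C4 alkene, trans to the C1 hydroxyl. That allylic transposition has no controlling element for regio- or stereochemistry. The chosen strategy costs more steps, but takes every stereocentre from 1 or from stereospecific steps and places the chlorine before the ring exists.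

Alternative 2: The disconnection cuts the C5–O bond of a bridged γ-lactone and the C2–Cl bond, leading back to the dihydroxy diene acid A3. In the forward key step Pd(OAc)2 with a quinone reoxidant and excess LiCl adds the C7 carboxylate to C5 and chloride to C2 of the diene, both anti to palladium. This gives chlorolactone A4 with the C3=C4 alkene in place. In its favour, A3 already holds C1 and C6, the cis-1,4 relation of the C5 oxygen and the C2 chlorine is what this divalent-palladium diene chemistry delivers, and the lactone marks the C5 oxygen off from the C6 oxygen. The target would be only a few steps away, so in length and in stereocentres set per step it is clearly stronger than the chosen route. Against it, A3 is not a catalogue chemical but the product of a whole-cell arene dihydroxylation, and it dehydrates to an aromatic acid under acidic oxidative conditions. The free C1 and C6 hydroxyls can compete as nucleophiles, and chloride must attack the allyl terminus C2 beside the quaternary carbon rather than the freer C4. After A4 the lactone must be reduced next to a secondary allylic chloride that hydride reagents displace, and the C6 benzoate must be in place before that reduction yet survive it, so protecting steps return. The chosen strategy is longer, but starts from purchased material, has no aromatisation-prone intermediate and keeps the ring oxygens apart by two ether types from the start.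

Alternative 3: The disconnection cuts the C3=C4 double bond and leads to the acyclic 1,7-diene A5, a pentose chain branched at C1 with a one-carbon unit. In the forward key step the second-generation Grubbs catalyst closes A5 to cyclohexene A6. A6 has the C1/C6 oxygens tied as an acetonide, C7 benzoylated, a C5 silyl ether and a C2 hydroxyl cis to the C1 oxygen. In its favour, ring-closing metathesis of such a diene to a six-membered ring is one of the most dependable ring closures and is certainly more secure than the key step chosen here. The acetonide also protects the cis C1/C6 diol economically. Against it, the metathesis creates no stereocentre, so the quaternary carbinol C1 and the C2 carbinol must both be set in the open chain. That needs a formaldehyde branching that leaves two similar hydroxymethyl groups to tell apart, and a vinyl addition to a neopentyl-type aldehyde with no reliable facial bias. The C2 hydroxyl of A6 must then be exchanged for chlorine with inversion at a secondary allylic carbon beside a quaternary centre, where transposition to C4 and ionisation compete. The step count is comparable. The chosen route gives up the certainty of the ring closure, but sets C1 and C2 together by chirality transfer and needs no substitution at C2.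

Key step: step 11

Remark on the chemistry: the acetal carbon of 4, 7, 9, 12–14, 16 and 17 is drawn as the thermodynamic epimer (aryl equatorial) and disappears in step 9; the anomeric carbon of lactol 20 is left undefined.

## Route

Step 1
Reactants: 1 D-xylose
Product: 2 D-xylono-1,4-lactone
Conditions: Br2, NaHCO3, H2O, 0–5 °C; concentrate, extract into EtOH
Reagents that add atoms: none
Why: Bromine-water oxidation of an aldose at the anomeric carbon (aldose to aldonolactone); NaHCO3 takes up HBr and the first-formed δ-lactone should settle as the γ-lactone on concentration. The three stereocentres are not touched.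

Step 2
Reactants: 2 D-xylono-1,4-lactone; 3 4-methoxybenzaldehyde dimethyl acetal
Product: 4 3,5-O-(4-methoxybenzylidene)-D-xylono-1,4-lactone
Conditions: cat. camphorsulfonic acid, MeCN, rt, MeOH removed under reduced pressure
Reagents that add atoms: 4-methoxybenzaldehyde dimethyl acetal COc1ccc(C(OC)OC)cc1
Why: Acid-catalysed transacetalisation under thermodynamic control; only O3 and O5 are cis on the lactone ring and can form the six-membered acetal, while the trans 2-hydroxyl cannot bridge and stays free. The acetal pairs the oxygens that become the C6 and C7 oxygens of the target.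

Step 3
Reactants: 4 3,5-O-(4-methoxybenzylidene)-D-xylono-1,4-lactone; 5 N,O-dimethylhydroxylamine hydrochloride
Product: 7 N-methoxy-N-methyl-3,5-O-(4-methoxybenzylidene)-D-xylonamide, via chloromagnesium N-methoxy-N-methylamide 6 (not isolated)
Conditions: iPrMgCl, THF, −20 → 0 °C; aq. NH4Cl
Reagents that add atoms: N,O-dimethylhydroxylamine hydrochloride CNOC.Cl
Why: Aminolysis of a lactone by a magnesium amide (Weinreb amide formation); the conditions are not Lewis acidic, so the acetal should survive, and the 2-alkoxide formed first shields the α-centre from epimerisation. Opening frees O4, so the two oxygens that need the same silyl group (future C5 and C1 oxygens) are now the only free hydroxyls.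

Step 4
Reactants: 7 N-methoxy-N-methyl-3,5-O-(4-methoxybenzylidene)-D-xylonamide; 8 triethylsilyl trifluoromethanesulfonate
Product: 9 N-methoxy-N-methyl-3,5-O-(4-methoxybenzylidene)-2,4-bis-O-(triethylsilyl)-D-xylonamide
Conditions: 2,6-lutidine, CH2Cl2, −78 → 0 °C
Reagents that add atoms: triethylsilyl trifluoromethanesulfonate CC[Si](CC)(CC)OS(=O)(=O)C(F)(F)F
Why: Silylation of two secondary alcohols with a silyl triflate and a hindered base; capping O4 also stops relactonisation. Triethylsilyl is chosen because one of these ethers ends on the tertiary C1 oxygen and must still come off under mild acidic fluoride.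

Step 5
Reactants: 9 N-methoxy-N-methyl-3,5-O-(4-methoxybenzylidene)-2,4-bis-O-(triethylsilyl)-D-xylonamide; 10 ethynyltrimethylsilane
Product: 12 1,2-dideoxy-5,7-O-(4-methoxybenzylidene)-4,6-bis-O-(triethylsilyl)-1-(trimethylsilyl)-D-xylo-hept-1-yn-3-ulose, via lithium (trimethylsilyl)acetylide 11 (not isolated)
Conditions: n-BuLi, THF, −78 °C; then 9, −78 → −20 °C; cold aq. NH4Cl
Reagents that add atoms: ethynyltrimethylsilane C#C[Si](C)(C)C
Why: Weinreb ketone synthesis: the chelated tetrahedral adduct holds until quench, so the acetylide adds once and the C3–C4 bond is made at the ketone level. The silyl cap keeps the ynone from conjugate addition of the liberated amine.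

Step 6
Reactants: 12 1,2-dideoxy-5,7-O-(4-methoxybenzylidene)-4,6-bis-O-(triethylsilyl)-1-(trimethylsilyl)-D-xylo-hept-1-yn-3-ulose
Product: 13 1,2-dideoxy-5,7-O-(4-methoxybenzylidene)-4,6-bis-O-(triethylsilyl)-1-(trimethylsilyl)-D-gulo-hept-1-ynitol
Conditions: Ru[(R,R)-TsNCH(Ph)CH(Ph)NH](η6-p-cymene) (2 mol%), iPrOH, rt
Reagents that add atoms: none
Why: Noyori asymmetric transfer hydrogenation of an α,β-acetylenic ketone, an outer-sphere hydride and proton transfer in which the alkynyl group plays the π-substituent. The (R,R) catalyst should deliver hydride to the face that gives the (S)-carbinol, that is the C4 oxygen anti to the C5 oxygen; reagent control is relied on to override the weak opposite Felkin–Anh bias of the α-silyloxy ketone.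

Step 7
Reactants: 13 1,2-dideoxy-5,7-O-(4-methoxybenzylidene)-4,6-bis-O-(triethylsilyl)-1-(trimethylsilyl)-D-gulo-hept-1-ynitol
Product: 14 1,2-dideoxy-5,7-O-(4-methoxybenzylidene)-4,6-bis-O-(triethylsilyl)-D-gulo-hept-1-ynitol
Conditions: cat. K2CO3, MeOH, 0 °C
Reagents that add atoms: none
Why: Methanolysis of the alkynyl C–Si bond (protodesilylation); secondary triethylsilyl ethers should survive catalytic carbonate at 0 °C, and the short cold exposure limits silyl shift to the neighbouring carbinol.

Step 8
Reactants: 14 1,2-dideoxy-5,7-O-(4-methoxybenzylidene)-4,6-bis-O-(triethylsilyl)-D-gulo-hept-1-ynitol; 15 N-chlorosuccinimide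
Product: 17 (E)-1-chloro-1,2-dideoxy-5,7-O-(4-methoxybenzylidene)-4,6-bis-O-(triethylsilyl)-D-gulo-hept-1-enitol, via alkenylzirconocene 16 (not isolated)
Conditions: Cp2Zr(H)Cl (2.5 equiv), THF, rt; then 15, 0 °C
Reagents that add atoms: N-chlorosuccinimide O=C1CCC(=O)N1Cl
Why: Hydrozirconation of a terminal alkyne (syn addition, zirconium on the terminal carbon) followed by electrophilic chlorination with retention should give only the (E)-chloroalkene. The first equivalent of hydride is consumed by the hydroxyl; oxygen on the allylic carbon is γ to zirconium, so no β-elimination is open.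

Step 9
Reactants: 17 (E)-1-chloro-1,2-dideoxy-5,7-O-(4-methoxybenzylidene)-4,6-bis-O-(triethylsilyl)-D-gulo-hept-1-enitol
Product: 18 (E)-1-chloro-1,2-dideoxy-5-O-(4-methoxybenzyl)-4,6-bis-O-(triethylsilyl)-D-gulo-hept-1-enitol
Conditions: iBu2AlH, CH2Cl2, −78 → 0 °C; aq. potassium sodium tartrate
Reagents that add atoms: none
Why: Regioselective reductive opening of a 4-methoxybenzylidene acetal: aluminium binds the less hindered primary oxygen, that C–O bond breaks and hydride quenches the oxocarbenium ion. The benzyl-type ether is left on the secondary oxygen (future C6 oxygen) and the primary hydroxyl (future C7) is freed.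

Step 10
Reactants: 18 (E)-1-chloro-1,2-dideoxy-5-O-(4-methoxybenzyl)-4,6-bis-O-(triethylsilyl)-D-gulo-hept-1-enitol
Product: 21 (E)-7-chloro-6,7-dideoxy-3-O-(4-methoxybenzyl)-2,4-bis-O-(triethylsilyl)-L-gluco-hept-6-enono-1,5-lactone, via hydroxy aldehyde 19 (not isolated), via lactol 20 (not isolated)
Conditions: TEMPO (20 mol%), PhI(OAc)2, CH2Cl2, rt
Reagents that add atoms: none
Why: Nitroxyl-catalysed oxidative lactonisation of a 1,5-diol: the oxoammonium ion oxidises the primary alcohol faster than the hindered, chlorine-deactivated secondary allylic one; the hydroxy aldehyde closes to the six-membered lactol, which is oxidised on to the lactone. No stereocentre is formed or epimerised under these near-neutral conditions; the product is the all-trans lactone with the chlorovinyl group cis to the C6 oxygen and trans to the C5 oxygen.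

Step 11
Reactants: 21 (E)-7-chloro-6,7-dideoxy-3-O-(4-methoxybenzyl)-2,4-bis-O-(triethylsilyl)-L-gluco-hept-6-enono-1,5-lactone
Product: 24 (1S,2R,5S,6R)-2-chloro-6-[(4-methoxybenzyl)oxy]-1,5-bis(triethylsilyloxy)cyclohex-3-ene-1-carboxylic acid, via silyl ketene acetal 22 (not isolated), via trimethylsilyl ester 23 (not isolated)
Conditions: LiN(SiMe3)2, Me3SiCl–Et3N (premixed), THF, −78 °C → rt; solvent exchange to PhMe, salts filtered off, 100 °C; then aq. citric acid, THF, 0 °C
Reagents that add atoms: none
Why: Proposed new method: enolisation of 21 in the presence of Me3SiCl traps the lactone enolate at once as the cyclic silyl ketene acetal 22, whose O–C7=C1 unit and C4-bound (E)-chlorovinyl group form an allyl vinyl ether; on heating, a concerted suprafacial [3,3] shift makes C1–C2, breaks the C4–O bond and moves the alkene to C3=C4, giving silyl ester 23 and, after hydrolysis, acid 24. The closest known reaction type is the Ireland–Claisen ring contraction of 6-alkenyl δ-lactones to cyclohex-3-enecarboxylic acids (and the thermal Claisen route from 5-vinyl glycals to carbasugars); a chlorine-bearing vinyl terminus has not been used, but chlorine is a modest σ-acceptor and π-donor that should neither block nor redirect the shift. The cyclohexene closes in the sigmatropic event itself, formally a 6-endo-trig attack of C1 on the chlorovinyl group, through a boat transition state (bicyclo[2.2.2]octane-like, bridgeheads C1 and C4) because the lactone ring forbids the chair. C1 is set by the C5–C6 tether: the vinyl group can reach only the ketene acetal face on its own side of the lactone, so C7 ends cis to the C5 oxygen and the C1 oxygen cis to the C6 oxygen. C2 is set by the alkene geometry: in the boat the (E)-chlorine lies on the side of the departing O–C7 bridge and ends cis to C7, trans to the C1 oxygen, while the C4 centre is consumed in the chirality transfer. The step therefore needs geometrically pure (E)-alkene, secured by the hydrozirconation of step 8, and the lactone configuration with vinyl cis to the C6 oxygen and trans to the C5 oxygen, secured by 1 and step 6. Internal silylation at −78 °C, with the C6–O bond held near the enolate plane in the all-equatorial lactone, should outrun β-elimination of the C6 alkoxide, and salt-free heating in toluene limits chloride exchange at the new allylic chloride; the slim benzyl-type ether is placed on the C6 oxygen because that oxygen leans toward the vinyl bridge in the boat.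

Step 12
Reactants: 24 (1S,2R,5S,6R)-2-chloro-6-[(4-methoxybenzyl)oxy]-1,5-bis(triethylsilyloxy)cyclohex-3-ene-1-carboxylic acid
Product: 26 [(1R,2R,5S,6R)-2-chloro-6-[(4-methoxybenzyl)oxy]-1,5-bis(triethylsilyloxy)cyclohex-3-en-1-yl]methanol, via mixed carbonic anhydride 25 (not isolated)
Conditions: iBuOCOCl, N-methylmorpholine, THF, −15 °C; then NaBH4, H2O, 0 °C; aq. NH4Cl
Reagents that add atoms: none
Why: Carboxyl activation as a mixed carbonic anhydride and borohydride reduction, mild enough to leave the allylic chloride, the alkene and the ethers. The carboxyl group is cis to chlorine, so neither β-lactone closure nor anti decarboxylative elimination is geometrically open while the carboxylate exists, and the intermediate aldehyde has no α-hydrogen.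

Step 13
Reactants: 26 [(1R,2R,5S,6R)-2-chloro-6-[(4-methoxybenzyl)oxy]-1,5-bis(triethylsilyloxy)cyclohex-3-en-1-yl]methanol
Product: 27 [(1R,2R,5S,6R)-2-chloro-6-hydroxy-1,5-bis(triethylsilyloxy)cyclohex-3-en-1-yl]methanol
Conditions: DDQ, CH2Cl2–pH 7 phosphate buffer, 0 °C → rt
Reagents that add atoms: none
Why: Oxidative cleavage of a p-methoxybenzyl ether: hydride abstraction gives an oxocarbenium ion that water hydrolyses. The buffered two-phase medium favours hydrolysis over trapping by the neighbouring C7 hydroxyl and spares the silyl ethers.

Step 14
Reactants: 27 [(1R,2R,5S,6R)-2-chloro-6-hydroxy-1,5-bis(triethylsilyloxy)cyclohex-3-en-1-yl]methanol; 28 benzoyl chloride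
Product: 29 [(1R,2R,5S,6R)-6-(benzoyloxy)-2-chloro-1,5-bis(triethylsilyloxy)cyclohex-3-en-1-yl]methyl benzoate
Conditions: pyridine, cat. DMAP, CH2Cl2, 0 °C → rt
Reagents that add atoms: benzoyl chloride O=C(Cl)c1ccccc1
Why: Nucleophile-catalysed acylation of the primary C7 and the secondary C6 hydroxyl in one operation; the C1 and C5 oxygens are silylated, so only the two oxygens that carry benzoates in the target can react.

Step 15
Reactants: 29 [(1R,2R,5S,6R)-6-(benzoyloxy)-2-chloro-1,5-bis(triethylsilyloxy)cyclohex-3-en-1-yl]methyl benzoate
Product: 30 [(1R,2R,5S,6R)-6-(benzoyloxy)-2-chloro-1,5-dihydroxycyclohex-3-en-1-yl]methyl benzoate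
Conditions: HF·pyridine, pyridine, THF, 0 °C → rt
Reagents that add atoms: none
Why: Fluoride-driven cleavage of both Si–O bonds under buffered acidic conditions. The freed tertiary hydroxyl is never an alkoxide, so the trans chlorohydrin should not close to the epoxide, and the benzoates should neither migrate nor hydrolyse.

## Compound list

1 | D-xylose (aldehydo form) | O=C[C@H](O)[C@@H](O)[C@H](O)CO | starting material
2 | D-xylono-1,4-lactone | O=C1[C@H](O)[C@@H](O)[C@@H](CO)O1 | intermediate
3 | 4-methoxybenzaldehyde dimethyl acetal | COc1ccc(C(OC)OC)cc1 | starting material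
4 | 3,5-O-(4-methoxybenzylidene)-D-xylono-1,4-lactone (2-OH free, aryl equatorial on the cis-fused dioxane) | O=C1[C@H](O)[C@H]2O[C@@H](c3ccc(OC)cc3)OC[C@H]2O1 | intermediate
5 | N,O-dimethylhydroxylamine hydrochloride | CNOC.Cl | starting material
6 | chloromagnesium N-methoxy-N-methylamide | CON(C)[Mg]Cl | intermediate
7 | N-methoxy-N-methyl-3,5-O-(4-methoxybenzylidene)-D-xylonamide (2-OH and 4-OH free) | CON(C)C(=O)[C@H](O)[C@H]1O[C@@H](c2ccc(OC)cc2)OC[C@H]1O | intermediate
8 | triethylsilyl trifluoromethanesulfonate | CC[Si](CC)(CC)OS(=O)(=O)C(F)(F)F | starting material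
9 | N-methoxy-N-methyl-3,5-O-(4-methoxybenzylidene)-2,4-bis-O-(triethylsilyl)-D-xylonamide | CON(C)C(=O)[C@H](O[Si](CC)(CC)CC)[C@H]1O[C@@H](c2ccc(OC)cc2)OC[C@H]1O[Si](CC)(CC)CC | intermediate
10 | ethynyltrimethylsilane | C#C[Si](C)(C)C | starting material
11 | lithium (trimethylsilyl)acetylide | [Li]C#C[Si](C)(C)C | intermediate
12 | 1,2-dideoxy-5,7-O-(4-methoxybenzylidene)-4,6-bis-O-(triethylsilyl)-1-(trimethylsilyl)-D-xylo-hept-1-yn-3-ulose (the silyl-capped ynone) | C[Si](C)(C)C#CC(=O)[C@H](O[Si](CC)(CC)CC)[C@H]1O[C@@H](c2ccc(OC)cc2)OC[C@H]1O[Si](CC)(CC)CC | intermediate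
13 | 1,2-dideoxy-5,7-O-(4-methoxybenzylidene)-4,6-bis-O-(triethylsilyl)-1-(trimethylsilyl)-D-gulo-hept-1-ynitol ((S)-carbinol at the future C4) | C[Si](C)(C)C#C[C@H](O)[C@H](O[Si](CC)(CC)CC)[C@H]1O[C@@H](c2ccc(OC)cc2)OC[C@H]1O[Si](CC)(CC)CC | intermediate
14 | 1,2-dideoxy-5,7-O-(4-methoxybenzylidene)-4,6-bis-O-(triethylsilyl)-D-gulo-hept-1-ynitol | C#C[C@H](O)[C@H](O[Si](CC)(CC)CC)[C@H]1O[C@@H](c2ccc(OC)cc2)OC[C@H]1O[Si](CC)(CC)CC | intermediate
15 | N-chlorosuccinimide | O=C1CCC(=O)N1Cl | starting material
16 | (E)-alkenylzirconocene chloride from 14, hydroxyl as its zirconocene alkoxide | Cl[Zr](C3C=CC=C3)(C4C=CC=C4)/C=C/[C@H](O[Zr](Cl)(C5C=CC=C5)C6C=CC=C6)[C@H](O[Si](CC)(CC)CC)[C@H]1O[C@@H](c2ccc(OC)cc2)OC[C@H]1O[Si](CC)(CC)CC | intermediate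
17 | (E)-1-chloro-1,2-dideoxy-5,7-O-(4-methoxybenzylidene)-4,6-bis-O-(triethylsilyl)-D-gulo-hept-1-enitol | Cl/C=C/[C@H](O)[C@H](O[Si](CC)(CC)CC)[C@H]1O[C@@H](c2ccc(OC)cc2)OC[C@H]1O[Si](CC)(CC)CC | intermediate
18 | (E)-1-chloro-1,2-dideoxy-5-O-(4-methoxybenzyl)-4,6-bis-O-(triethylsilyl)-D-gulo-hept-1-enitol (3-OH and 7-OH free) | Cl/C=C/[C@H](O)[C@H](O[Si](CC)(CC)CC)[C@@H](OCc1ccc(OC)cc1)[C@H](O[Si](CC)(CC)CC)CO | intermediate
19 | (E)-7-chloro-6,7-dideoxy-3-O-(4-methoxybenzyl)-2,4-bis-O-(triethylsilyl)-aldehydo-L-gluco-hept-6-enose (5-OH free) | Cl/C=C/[C@H](O)[C@H](O[Si](CC)(CC)CC)[C@@H](OCc1ccc(OC)cc1)[C@H](O[Si](CC)(CC)CC)C=O | intermediate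
20 | pyranose lactol of 19 (both anomers) | OC1[C@@H](O[Si](CC)(CC)CC)[C@H](OCc2ccc(OC)cc2)[C@@H](O[Si](CC)(CC)CC)[C@H](/C=C/Cl)O1 | intermediate
21 | (E)-7-chloro-6,7-dideoxy-3-O-(4-methoxybenzyl)-2,4-bis-O-(triethylsilyl)-L-gluco-hept-6-enono-1,5-lactone, i.e. (3S,4R,5S,6S)-6-[(E)-2-chloroethenyl]-4-[(4-methoxybenzyl)oxy]-3,5-bis(triethylsilyloxy)oxan-2-one | O=C1[C@@H](O[Si](CC)(CC)CC)[C@H](OCc2ccc(OC)cc2)[C@@H](O[Si](CC)(CC)CC)[C@H](/C=C/Cl)O1 | intermediate
22 | cyclic silyl ketene acetal of 21 (C7=C1 double bond, trimethylsilyloxy on C7; C6, C5, C4 as in 21) | C[Si](C)(C)OC1=C(O[Si](CC)(CC)CC)[C@H](OCc2ccc(OC)cc2)[C@@H](O[Si](CC)(CC)CC)[C@H](/C=C/Cl)O1 | intermediate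
23 | trimethylsilyl ester of 24 | C[Si](C)(C)OC(=O)[C@]1(O[Si](CC)(CC)CC)[C@H](Cl)C=C[C@H](O[Si](CC)(CC)CC)[C@H]1OCc2ccc(OC)cc2 | intermediate
24 | (1S,2R,5S,6R)-2-chloro-6-[(4-methoxybenzyl)oxy]-1,5-bis(triethylsilyloxy)cyclohex-3-ene-1-carboxylic acid (Cl cis to CO2H, 1-O cis to 6-O, 5-O trans to 6-O) | OC(=O)[C@]1(O[Si](CC)(CC)CC)[C@H](Cl)C=C[C@H](O[Si](CC)(CC)CC)[C@H]1OCc2ccc(OC)cc2 | intermediate
25 | isobutyl carbonic mixed anhydride of 24 | CC(C)COC(=O)OC(=O)[C@]1(O[Si](CC)(CC)CC)[C@H](Cl)C=C[C@H](O[Si](CC)(CC)CC)[C@H]1OCc2ccc(OC)cc2 | intermediate
26 | [(1R,2R,5S,6R)-2-chloro-6-[(4-methoxybenzyl)oxy]-1,5-bis(triethylsilyloxy)cyclohex-3-en-1-yl]methanol | OC[C@]1(O[Si](CC)(CC)CC)[C@H](Cl)C=C[C@H](O[Si](CC)(CC)CC)[C@H]1OCc2ccc(OC)cc2 | intermediate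
27 | [(1R,2R,5S,6R)-2-chloro-6-hydroxy-1,5-bis(triethylsilyloxy)cyclohex-3-en-1-yl]methanol | OC[C@]1(O[Si](CC)(CC)CC)[C@H](Cl)C=C[C@H](O[Si](CC)(CC)CC)[C@H]1O | intermediate
28 | benzoyl chloride | O=C(Cl)c1ccccc1 | starting material
29 | [(1R,2R,5S,6R)-6-(benzoyloxy)-2-chloro-1,5-bis(triethylsilyloxy)cyclohex-3-en-1-yl]methyl benzoate | O=C(OC[C@]1(O[Si](CC)(CC)CC)[C@H](Cl)C=C[C@H](O[Si](CC)(CC)CC)[C@H]1OC(=O)c1ccccc1)c1ccccc1 | intermediate
30 | [(1R,2R,5S,6R)-6-(benzoyloxy)-2-chloro-1,5-dihydroxycyclohex-3-en-1-yl]methyl benzoate (CNP0326102.1) | O=C(OC[C@]1(O)[C@H](Cl)C=C[C@H](O)[C@H]1OC(=O)c1ccccc1)c1ccccc1 | target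

## Step count and least certain steps

Total: 15 steps. Longest linear sequence: 15 steps, from 1 to 30; the route is fully linear.

Step 11 (key step). Three things may go wrong. The C6 alkoxide may be lost by β-elimination from the enolate before it is silylated. The boat transition state may demand a temperature at which the ketene acetal decomposes or the new allylic chloride exchanges or ionises, scrambling C2. The amide base may also deprotonate the chlorovinyl group. The cause in each case is that the rearrangement combines a strained boat with a heteroatom-bearing terminus that has no direct precedent.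

Step 6. Facial selectivity may be poor because the catalyst must override the opposite Felkin–Anh preference of the α-silyloxy ketone; slow turnover at the hindered ketone is the second concern. Fallback, setting out from 9 and returning at 14: reduction of the amide with iBu2AlH at −78 °C gives the aldehyde F1. Addition of ethynylmagnesium bromide under non-chelating conditions then gives 14 directly. In an aldehyde addition the Felkin–Anh bias of the α-silyloxy group favours the wanted anti carbinol, so substrate control replaces reagent control, and step 7 is saved.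

Step 10. The secondary allylic alcohol may be oxidised in competition with the primary one, or the centre α to the intermediate aldehyde may epimerise, because both hydroxyls are free during the oxidation. Fallback, setting out from 14 and returning at 21: the acetal is opened with iBu2AlH first to give the alkynyl diol F2. Its oxidative lactonisation, in which the competing secondary alcohol is the less readily oxidised propargylic one, gives the alkynyl lactone F3. Hydrozirconation with Cp2Zr(H)Cl (one equivalent suffices, no hydroxyl being present, and alkyne addition outpaces lactone reduction) and chlorination with 15 then give 21.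

Step 12. Hydride may attack the carbonate carbonyl of 25 instead of the neopentyl-type acyl carbon and return the acid, or the triethylsilyl group may shift from the tertiary oxygen to the new primary alkoxide in the basic medium. Fallback, setting out from 24 and returning at 26: esterification with trimethylsilyldiazomethane gives the methyl ester F4. Reduction with iBu2AlH at −78 °C, with a non-basic quench from an aluminium alkoxide, gives 26.

Step 13. The oxocarbenium ion may be trapped by the neighbouring C7 hydroxyl to give a cyclic acetal instead of being hydrolysed, because that hydroxyl is held next to the ether oxygen. Fallback, setting out from 26 and returning at 29: the primary hydroxyl is benzoylated first with 28 to give the monobenzoate F5. Oxidative ether cleavage with DDQ, now without a participating neighbour, gives the alcohol F6, and a second benzoylation gives 29.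

## Further compounds

F1 | step 6 | 3,5-O-(4-methoxybenzylidene)-2,4-bis-O-(triethylsilyl)-aldehydo-D-xylose | O=C[C@H](O[Si](CC)(CC)CC)[C@H]1O[C@@H](c2ccc(OC)cc2)OC[C@H]1O[Si](CC)(CC)CC
F2 | step 10 | 1,2-dideoxy-5-O-(4-methoxybenzyl)-4,6-bis-O-(triethylsilyl)-D-gulo-hept-1-ynitol (alkynyl diol) | C#C[C@H](O)[C@H](O[Si](CC)(CC)CC)[C@@H](OCc1ccc(OC)cc1)[C@H](O[Si](CC)(CC)CC)CO
F3 | step 10 | 6,7-dideoxy-3-O-(4-methoxybenzyl)-2,4-bis-O-(triethylsilyl)-L-gluco-hept-6-ynono-1,5-lactone (alkynyl lactone) | O=C1[C@@H](O[Si](CC)(CC)CC)[C@H](OCc2ccc(OC)cc2)[C@@H](O[Si](CC)(CC)CC)[C@H](C#C)O1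
F4 | step 12 | methyl ester of 24 | COC(=O)[C@]1(O[Si](CC)(CC)CC)[C@H](Cl)C=C[C@H](O[Si](CC)(CC)CC)[C@H]1OCc2ccc(OC)cc2
F5 | step 13 | C7 monobenzoate of 26 | O=C(OC[C@]1(O[Si](CC)(CC)CC)[C@H](Cl)C=C[C@H](O[Si](CC)(CC)CC)[C@H]1OCc2ccc(OC)cc2)c1ccccc1
F6 | step 13 | C7 monobenzoate with free C6 hydroxyl | O=C(OC[C@]1(O[Si](CC)(CC)CC)[C@H](Cl)C=C[C@H](O[Si](CC)(CC)CC)[C@H]1O)c1ccccc1
A1 | alternative 1 | (1-hydroxycyclohexa-2,5-dien-1-yl)methyl benzoate | O=C(OCC1(O)C=CCC=C1)c1ccccc1
A2 | alternative 1 | syn epoxy alcohol from A1, C1, C5 and C6 set | O=C(OC[C@]1(O)C=CC[C@H]2O[C@@H]12)c1ccccc1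
A3 | alternative 2 | (1S,6R)-1,6-dihydroxycyclohexa-2,4-diene-1-carboxylic acid | OC(=O)[C@]1(O)C=CC=C[C@H]1O
A4 | alternative 2 | 2-chloro-1,8-dihydroxy-6-oxabicyclo[3.2.1]oct-3-en-7-one with the target configuration | O=C1[C@]2(O)[C@H](Cl)C=C[C@H](O1)[C@H]2O
A5 | alternative 3 | acyclic 1,7-diene with C1/C6 acetonide, C7 benzoate, C2 hydroxyl and C5 triisopropylsilyl ether | C=C[C@H](O)[C@]1(COC(=O)c2ccccc2)OC(C)(C)O[C@@H]1[C@@H](O[Si](C(C)C)(C(C)C)C(C)C)C=C
A6 | alternative 3 | cyclohexene from A5 with C1/C6 acetonide, C7 benzoate, C2 hydroxyl cis to the C1 oxygen and C5 triisopropylsilyl ether | O=C(c1ccccc1)OC[C@]2(OC(C)(C)O3)[C@@H](O)C=C[C@H](O[Si](C(C)C)(C(C)C)C(C)C)[C@H]23
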